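**Retrosynthetic overview**

1. The ester side chain is cut at its CH2–C(CH3)= bond: B-alkyl Suzuki–Miyaura coupling of a 1-vinyl decalindiol with the (E)-enol triflate of methyl acetoacetate (last step).
2. Ring B (decalin C1, C2, C3, C4, C4a, C8a; C1 bears the side chain, C2 the tertiary OH, C4 the secondary OH) is cut at C3–C4 and at C1–C2. Its array C4(OH)–C3H2–C2(OH)(CH3) is an acetone unit bridging C4 and C1, the two-carbon arm on C1 is the vinyl group left by a γ-selective allyl transfer, and the 4-OH, the 2-OH and the C1 arm are all equatorial on ring B, as an all-chair closure delivers. Ring B is therefore made in one flask from a ring-A aldehyde carrying an (E)-allylboronate, acetone and L-proline.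
3. The allylboronate comes from cross-metathesis of a vinyl group. The trans vinyl aldehyde comes from enantioselective radical-cation α-allylation of an acyclic ω-formyl allylsilane, which closes ring A at the C4a–C8a bond and sets both ring-A stereocentres.
4. The acyclic aldehyde is assembled from 5-chloropent-1-yne (carboalumination, silylmethyl coupling) and 3-methylbut-2-enal (conjugate addition).
5. Order of ring formation: ring A (step 4), then ring B (step 6).

Key step: step 6

Remark: the enantiomer of the imidazolidinone that gives the (1R) configuration at the formyl-bearing carbon of 9 is used in step 4.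

**Step 1**
Reactants: 1 5-chloropent-1-yne
Product: 3 (E)-5-chloro-1-iodo-2-methylpent-1-ene, via alkenylalane 2 (not isolated)
Conditions: Me3Al (2 equiv), Cp2ZrCl2 (0.25 equiv), CH2Cl2, 0 °C to rt; then I2, THF, −30 to 0 °C
Reagents that add atoms: trimethylaluminium, C[Al](C)C; iodine, II
Why: Zirconium-catalysed Negishi carboalumination adds methyl and aluminium syn across the terminal alkyne with the metal on the terminal carbon, and iodinolysis of the carbon–aluminium bond with retention should give the (E)-iodide, the primary chloride being inert; no stereocentre is formed.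

**Step 2**
Reactants: 3 (E)-5-chloro-1-iodo-2-methylpent-1-ene
Product: 4 [(E)-6-chloro-3-methylhex-2-en-1-yl]trimethylsilane
Conditions: Me3SiCH2MgCl (1.5 equiv), Pd(PPh3)4 (3 mol%), THF, 0 °C to rt
Reagents that add atoms: (trimethylsilyl)methylmagnesium chloride, C[Si](C)(C)C[Mg]Cl
Why: Kumada–Corriu coupling of the alkenyl iodide with the silylmethyl Grignard reagent proceeds with retention of olefin geometry and much faster than any reaction at the alkyl chloride, so the (E)-allylsilane should result.

**Step 3**
Reactants: 4 [(E)-6-chloro-3-methylhex-2-en-1-yl]trimethylsilane; 5 3-methylbut-2-enal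
Product: 8 (E)-3,3,7-trimethyl-9-(trimethylsilyl)non-7-enal, via Grignard reagent 6 (not isolated), via silyl enol ether 7 (not isolated)
Conditions: Mg, THF, 60 °C; then 5, CuBr·SMe2 (10 mol%), Me3SiCl (2 equiv), DMPU, THF, −78 to −30 °C; then 10% aq. citric acid, THF, 0 °C
Reagents that add atoms: none
Why: Copper-catalysed, chlorosilane-accelerated conjugate addition of the primary Grignard reagent to the β,β-disubstituted enal creates the gem-dimethyl quaternary carbon (no stereocentre), and the enol silane is hydrolysed under conditions too mild to protodesilylate the allylsilane.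

**Step 4**
Reactants: 8 (E)-3,3,7-trimethyl-9-(trimethylsilyl)non-7-enal
Product: 9 (1R,2S)-2-ethenyl-2,6,6-trimethylcyclohexane-1-carbaldehyde
Conditions: cis-5-benzyl-2-tert-butyl-3-methylimidazolidin-4-one·CF3CO2H (20 mol%, the enantiomer that delivers the (1R) product), (NH4)2Ce(NO3)6 (2.2 equiv), NaHCO3 (2.2 equiv), H2O (2 equiv), DME, −20 °C
Reagents that add atoms: none
Why: In this intramolecular organo-SOMO α-allylation, one-electron oxidation of the catalyst-bound enamine by tetravalent cerium gives a radical cation that is captured 6-exo by the trisubstituted allylsilane, and a second oxidation with loss of silicon releases the vinyl group; the imidazolidinone shields one face of the radical cation and sets the formyl-bearing centre, and a chair transition state with both π-systems equatorial (the bulky silylmethyl-bearing arm rather than methyl) should set the quaternary centre with vinyl trans to formyl.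

**Step 5**
Reactants: 9 (1R,2S)-2-ethenyl-2,6,6-trimethylcyclohexane-1-carbaldehyde; 10 2-allyl-4,4,5,5-tetramethyl-1,3,2-dioxaborolane
Product: 11 (1R,2S)-2,6,6-trimethyl-2-[(E)-3-(4,4,5,5-tetramethyl-1,3,2-dioxaborolan-2-yl)prop-1-en-1-yl]cyclohexane-1-carbaldehyde
Conditions: 10 (4 equiv), second-generation Hoveyda–Grubbs catalyst RuCl2(H2IMes)(=CH-C6H4-2-OiPr) (5 mol%), CH2Cl2, 40 °C
Reagents that add atoms: none
Why: Olefin cross-metathesis of a hindered vinyl group that cannot homodimerise with an excess of a reactive allylboronate is selective for the cross product and, because of the quaternary allylic carbon, for the (E)-olefin; the aldehyde is tolerated and neither stereocentre is touched.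

**Step 6**
Reactants: 11 (1R,2S)-2,6,6-trimethyl-2-[(E)-3-(4,4,5,5-tetramethyl-1,3,2-dioxaborolan-2-yl)prop-1-en-1-yl]cyclohexane-1-carbaldehyde; 12 acetone
Product: 15 (1S,2S,4R,4aR,8aR)-1-ethenyl-2,5,5,8a-tetramethyldecahydronaphthalene-2,4-diol, via aldol adduct 13 (not isolated), via borate ester 14 (not isolated)
Conditions: L-proline (30 mol%), acetone/DMSO 1:4 (0.05 M), 25 °C, then 50 °C; aq. NaHCO3 work-up
Reagents that add atoms: none
Why: Proposed new method: L-proline and acetone form an enamine whose terminal carbon adds to the re face of the hindered α-branched aldehyde through the hydrogen-bonded enamine transition state to give ketol 13, and the methyl ketone so created is then allylated within the same molecule by the γ-carbon of the (E)-allylboronate through a closed Zimmerman–Traxler chair, with transposition of the double bond to the vinyl group and formation of borate 14. The closest known reaction types are the proline-catalysed acetone aldol of α-branched aldehydes and the thermal intramolecular allylboration of carbonyl groups by (E)-allyl pinacolboronates; their combination as a one-flask annulation with acetone as the two-carbon unit is the new element. Ring B is closed by a 6-exo-trig attack of the allyl γ-carbon on the ketone carbonyl, the boron–oxygen chair being fused trans to the forming cyclohexane, which is itself fused trans to ring A. The secondary carbinol C4 is set by the catalyst, (S)-proline giving the (R)-alcohol as with other α-branched aldehydes; the tertiary carbinol C2 and C1 are set by the all-chair transition state, in which the (E)-olefin places the quaternary C8a equatorial on the boron chair and the ketone places its ring methylene equatorial and its methyl axial, so that O–B and vinyl end up trans-diequatorial and the C2 methyl axial, as in the target. The step needs the aldol to precede allyl transfer and the closure to be non-chelated: the boronate cannot reach the aldehyde of its own molecule (a cyclobutane would result), pinacol allylboronates are inert to acetone at 25 °C, and the pinacol ester does not exchange with the new secondary hydroxyl. Mild warming then should drive the closure, and aqueous work-up hydrolyses the borate to diol 15.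

**Step 7**
Reactants: 16 methyl acetoacetate
Product: 17 methyl (2E)-3-{[(trifluoromethyl)sulfonyl]oxy}but-2-enoate
Conditions: (CF3SO2)2O (1.2 equiv), aq. Me4NOH, hexanes, 5–10 °C
Reagents that add atoms: trifluoromethanesulfonic anhydride, O=S(=O)(OS(=O)(=O)C(F)(F)F)C(F)(F)F
Why: O-sulfonylation of the non-chelated tetramethylammonium enolate of the β-keto ester, which adopts the extended geometry, should give the (E)-enol triflate (triflate trans to the ester), whereas a chelating lithium counter-ion would give the (Z)-isomer.

**Step 8**
Reactants: 15 (1S,2S,4R,4aR,8aR)-1-ethenyl-2,5,5,8a-tetramethyldecahydronaphthalene-2,4-diol; 17 methyl (2E)-3-{[(trifluoromethyl)sulfonyl]oxy}but-2-enoate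
Product: 19 methyl (2E)-5-[(1S,2S,4R,4aR,8aR)-2,4-dihydroxy-2,5,5,8a-tetramethyldecahydronaphthalen-1-yl]-3-methylpent-2-enoate (CNP0289884.1), via alkylborane 18 (not isolated)
Conditions: 9-BBN (3 equiv), THF, 0 °C to rt; then 17, Pd(dppf)Cl2 (5 mol%), aq. K3PO4, THF/DMF, rt to 50 °C
Reagents that add atoms: none
Why: Hydroboration places boron on the terminal carbon of the vinyl group and the B-alkyl Suzuki–Miyaura coupling with the enol triflate proceeds with retention of the (E)-geometry, the phosphate base sparing the methyl ester; excess borane covers transient O-borylation of the hydroxyls, which is undone in the aqueous base, and no stereocentre is touched.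

**Compound list**

1 | 5-chloropent-1-yne | C#CCCCCl | starting material
2 | [(E)-5-chloro-2-methylpent-1-en-1-yl]dimethylalumane | C[Al](C)/C=C(\C)CCCCl | intermediate
3 | (E)-5-chloro-1-iodo-2-methylpent-1-ene | ClCCC/C(C)=C/I | intermediate
4 | [(E)-6-chloro-3-methylhex-2-en-1-yl]trimethylsilane | ClCCC/C(C)=C/C[Si](C)(C)C | intermediate
5 | 3-methylbut-2-enal | CC(C)=CC=O | starting material
6 | [(E)-4-methyl-6-(trimethylsilyl)hex-4-en-1-yl]magnesium chloride | Cl[Mg]CCC/C(C)=C/C[Si](C)(C)C | intermediate
7 | trimethyl{[(7E)-3,3,7-trimethyl-9-(trimethylsilyl)nona-1,7-dien-1-yl]oxy}silane (enol ether as E/Z mixture) | C[Si](C)(C)OC=CC(C)(C)CCC/C(C)=C/C[Si](C)(C)C | intermediate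
8 | (E)-3,3,7-trimethyl-9-(trimethylsilyl)non-7-enal | O=CCC(C)(C)CCC/C(C)=C/C[Si](C)(C)C | intermediate
9 | (1R,2S)-2-ethenyl-2,6,6-trimethylcyclohexane-1-carbaldehyde | C=C[C@]1(C)CCCC(C)(C)[C@H]1C=O | intermediate
10 | 2-allyl-4,4,5,5-tetramethyl-1,3,2-dioxaborolane | C=CCB1OC(C)(C)C(C)(C)O1 | starting material
11 | (1R,2S)-2,6,6-trimethyl-2-[(E)-3-(4,4,5,5-tetramethyl-1,3,2-dioxaborolan-2-yl)prop-1-en-1-yl]cyclohexane-1-carbaldehyde | CC1(C)OB(C/C=C/[C@]2(C)CCCC(C)(C)[C@H]2C=O)OC1(C)C | intermediate
12 | acetone | CC(C)=O | starting material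
13 | (4R)-4-hydroxy-4-{(1R,2S)-2,6,6-trimethyl-2-[(E)-3-(4,4,5,5-tetramethyl-1,3,2-dioxaborolan-2-yl)prop-1-en-1-yl]cyclohexyl}butan-2-one | CC1(C)OB(C/C=C/[C@]2(C)CCCC(C)(C)[C@H]2[C@H](O)CC(C)=O)OC1(C)C | intermediate
14 | 2-{[(1S,2S,4R,4aR,8aR)-1-ethenyl-4-hydroxy-2,5,5,8a-tetramethyldecahydronaphthalen-2-yl]oxy}-4,4,5,5-tetramethyl-1,3,2-dioxaborolane | C=C[C@H]1[C@]2(C)CCCC(C)(C)[C@H]2[C@H](O)C[C@]1(C)OB1OC(C)(C)C(C)(C)O1 | intermediate
15 | (1S,2S,4R,4aR,8aR)-1-ethenyl-2,5,5,8a-tetramethyldecahydronaphthalene-2,4-diol | C=C[C@H]1[C@]2(C)CCCC(C)(C)[C@H]2[C@H](O)C[C@]1(C)O | intermediate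
16 | methyl acetoacetate (methyl 3-oxobutanoate) | COC(=O)CC(C)=O | starting material
17 | methyl (2E)-3-{[(trifluoromethyl)sulfonyl]oxy}but-2-enoate | COC(=O)/C=C(\C)OS(=O)(=O)C(F)(F)F | intermediate
18 | 9-{2-[(1S,2S,4R,4aR,8aR)-2,4-dihydroxy-2,5,5,8a-tetramethyldecahydronaphthalen-1-yl]ethyl}-9-borabicyclo[3.3.1]nonane | C1CC2CCCC(C1)B2CC[C@H]1[C@]2(C)CCCC(C)(C)[C@H]2[C@H](O)C[C@]1(C)O | intermediate
19 | methyl (2E)-5-[(1S,2S,4R,4aR,8aR)-2,4-dihydroxy-2,5,5,8a-tetramethyldecahydronaphthalen-1-yl]-3-methylpent-2-enoate | COC(=O)/C=C(\C)CC[C@H]1[C@]2(C)CCCC(C)(C)[C@H]2[C@H](O)C[C@]1(C)O | target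

**Step count and risks**

Total step count: 8. Longest linear sequence: 7 steps (steps 1 to 6, then 8; step 7 is a one-step side branch).

Steps most likely to fail:

1. Step 6 (proposed new method). The ring closure may stall, because a hindered ketone must be attacked by a γ-carbon flanked by a quaternary centre; retro-aldol cleavage or allyl transfer to the solvent acetone would then compete on warming. The closure may also leak through a cis-fused transition state and epimerise the tertiary carbinol. The fallback uses known chemistry, sets out from 9 and comes back at 15. Aldehyde 9 alone is taken through the proline-catalysed acetone aldol to the vinyl ketol F1, which is silylated (Et3SiCl, imidazole, DMF) to the triethylsilyl ether F2. Cross-metathesis with (Z)-but-2-ene-1,4-diyl diacetate (second-generation Hoveyda–Grubbs catalyst) gives the (E)-allylic acetate F3. Umpolung with Pd(PPh3)4 and InI in THF then generates an allylindium species, far more nucleophilic than the boronate, which adds to the ketone through a closed chair to give the silyl ether F4. Bu4NF in THF gives 15.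

2. Step 4. The two chair transition states (methyl axial versus alkenyl arm axial, both against the axial methyl of the gem-dimethyl carbon) may be poorly discriminated, giving the cis aldehyde; the cyclisation at the congested α-carbon may also be slow enough for over-oxidation to compete. The fallback sets out from 8 and comes back at 9. If the alkenyl-axial chair is preferred, the imidazolidinone antipode that leads to the (1S) series is used instead, and 8 is cyclised under the same conditions to the cis aldehyde F5. Its formyl-bearing centre alone is then inverted by enolisation (DBU, toluene, 60 °C), which converts F5 into 9; 9 is separated by chromatography and recovered F5 is re-equilibrated.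

3. Step 5. Metathesis at the neopentyl-type vinyl group may be slow and outlast the catalyst, and the allylboronate may be partly lost by protodeboronation or double-bond migration during purification. The fallback sets out from 9 and comes back at 11. Aldehyde 9 is converted (HC(OMe)3, MeOH, pyridinium p-toluenesulfonate) into the dimethyl acetal F6. Ozonolysis (O3, CH2Cl2, −78 °C; Me2S) gives the acetal aldehyde F7. Boron–Wittig olefination with CH2(Bpin)2 and lithium 2,2,6,6-tetramethylpiperidide (THF, −78 °C to rt) gives the (E)-alkenylboronate F8. Matteson homologation (ICH2Cl, n-BuLi, THF, −78 °C to rt) gives the allylboronate acetal F9, and mild hydrolysis (pyridinium p-toluenesulfonate, acetone/H2O) returns 11.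

**Further compounds**

F1 | step 6 | (4R)-4-[(1R,2S)-2-ethenyl-2,6,6-trimethylcyclohexyl]-4-hydroxybutan-2-one | C=C[C@]1(C)CCCC(C)(C)[C@H]1[C@H](O)CC(C)=O
F2 | step 6 | (4R)-4-[(1R,2S)-2-ethenyl-2,6,6-trimethylcyclohexyl]-4-[(triethylsilyl)oxy]butan-2-one | C=C[C@]1(C)CCCC(C)(C)[C@H]1[C@H](O[Si](CC)(CC)CC)CC(C)=O
F3 | step 6 | (2E)-3-{(1S,2R)-1,3,3-trimethyl-2-[(1R)-3-oxo-1-(triethylsilyloxy)butyl]cyclohexyl}prop-2-en-1-yl acetate | CC(=O)OC/C=C/[C@]1(C)CCCC(C)(C)[C@H]1[C@H](O[Si](CC)(CC)CC)CC(C)=O
F4 | step 6 | (1S,2S,4R,4aR,8aR)-1-ethenyl-2,5,5,8a-tetramethyl-4-[(triethylsilyl)oxy]decahydronaphthalen-2-ol | C=C[C@H]1[C@]2(C)CCCC(C)(C)[C@H]2[C@H](O[Si](CC)(CC)CC)C[C@]1(C)O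
F5 | step 4 | (1S,2S)-2-ethenyl-2,6,6-trimethylcyclohexane-1-carbaldehyde | C=C[C@]1(C)CCCC(C)(C)[C@@H]1C=O
F6 | step 5 | (1S,2R)-2-(dimethoxymethyl)-1-ethenyl-1,3,3-trimethylcyclohexane | C=C[C@]1(C)CCCC(C)(C)[C@H]1C(OC)OC
F7 | step 5 | (1R,2R)-2-(dimethoxymethyl)-1,3,3-trimethylcyclohexane-1-carbaldehyde | O=C[C@]1(C)CCCC(C)(C)[C@H]1C(OC)OC
F8 | step 5 | 2-{(E)-2-[(1S,2R)-2-(dimethoxymethyl)-1,3,3-trimethylcyclohexyl]ethenyl}-4,4,5,5-tetramethyl-1,3,2-dioxaborolane | CC1(C)OB(/C=C/[C@]2(C)CCCC(C)(C)[C@H]2C(OC)OC)OC1(C)C
F9 | step 5 | 2-{(E)-3-[(1S,2R)-2-(dimethoxymethyl)-1,3,3-trimethylcyclohexyl]prop-2-en-1-yl}-4,4,5,5-tetramethyl-1,3,2-dioxaborolane | CC1(C)OB(C/C=C/[C@]2(C)CCCC(C)(C)[C@H]2C(OC)OC)OC1(C)C
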